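**The product.** The product is a chain, and the average length divides the monomer in chains by the chains begun. So you need two amounts. Take the statistical zero of the scale: each initiator begins exactly one chain.

the same everywhere: initiator 0.29 mol%

| charge | free monomer | remark | time |
|---|---|---|---|
| grey | 2 M (fed, over 3.0 min) | the very flask that is asked about, followed so far; the fed solution adds 0.20 times the starting volume |  |
| ochre | 1.3 M (fed, over 3.0 min) | run made earlier; the fed solution adds 0.20 times the starting volume |  |
| flask | 2.0 M (fed, over 3.0 min) | the fed solution adds 0.20 times the starting volume | 30 min |

| run | time / min | monomer in chains / % | free monomer / % |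
|---|---|---|---|
| grey | 1.50 | 8.5 | 40.2 |
| grey | 4.00 | 20.4 | 77.4 |
| grey | 8.00 | 20.6 | 78.1 |
| grey | 12.0 | 23.1 | 78.0 |
| ochre | 4.00 | 13.0 | 85.4 |
| ochre | 10.0 | 14.4 | 83.8 |
| ochre | 20.0 | 15.2 | 83.4 |
| ochre | 30.0 | 15.6 | 85.3 |

(standard deviation of a reading: 1 percentage point)

- every charge counts on the volume at the start, and the solution that is fed holds the whole dose
- the average divides the monomer in chains by the number of chains begun, living and dead together
- the earlier runs do not show the number of chains; that part of a forecast is a guess
- percentages count the whole charge, also what has not yet gone in

- whether the average number of monomer units in a chain (chains begun, living or dead) reaches 300 by 30 min (no / yes)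
- average number of monomer units in a chain (chains begun, living or dead) at 30 min

**My reckoning.** Grey is the asked recipe. After its feed, its monomer in chains averages 21.4%, against a loading of 0.29 mol%. Their ratio, a reading with the scatter of these points, gives 73.7 units per initiator. Ochre gives 50.2, less at its lower concentration, so carry this ratio only at the same c(free monomer). With this monomer in chains, reaching 300 in the flask would need under a quarter of the initiator to begin chains, which the earlier runs leave open, but I answer no.

**The forecast.** It says no and 80, with “each initiator starts one chain”. Its number stands above mine, since it takes about 23% in chains.

**The flask.** The flask gives no and 76.5.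

    monomer in chains + living end → free monomer + living end, rate k1*[living end] as long as [monomer in chains] is above zero (k = 0.540 s⁻¹)
    free monomer + initiator → living end + monomer in chains (k = 0.110 M⁻¹ s⁻¹)
    living end → dead end (k = 0.0210 s⁻¹)
    free monomer + living end → monomer in chains + living end, rate k4*[living end]*[free monomer] (k = 3.10 M⁻¹ s⁻¹)

At 30.0 min the flask is at rest: c(living end) is 0 M, the initiator, its limiting reagent, is at 0% of its charge, and free monomer stands at 78%. The length already reads 76.5 at 15.0 min, and at 300 min, ten times the asked time, it reads 76.5. The one-chain step held: c(dead end) is 0.00483 M, and the initiator charge over the final volume is 0.00483 M.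

**Second flask.** Take the same flask with less initiator, 0.12 mol%: the ratio gives 8.84% in chains. This neighbour flask, computed, gives 10.4%, with length 87.0.

The data come from a simulation with constants of no real substance.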